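Target over cross product is the ratio behind the shares asked here. Call it the fork ratio; the usual term is selectivity. The ratio compares what stands in the flask at a reading.

| setting | oak | alder | cedar | larch | Sunday's | Thursday's | Saturday's | Tuesday's |
|---|---|---|---|---|---|---|---|---|
| starting material | 13 mM | 13 mM | 13 mM | 20 mM | 13 mM | 13 mM | 13 mM | 13 mM |
| coupling partner | 16.9 mM | 16.9 mM | 16.9 mM | 16.9 mM | 16.9 mM (in portions, 4, over 80 s) | 16.9 mM | 16.9 mM | 16.9 mM (fed, over 80 s) |
| second substrate | 65 mM | 32 mM | 130 mM | 65 mM | 65.0 mM | 65.0 mM | 65.0 mM (fed, over 80 s) | 65.0 mM |
| remark | run made earlier | run made earlier | run made earlier | run made earlier | first portion at the start, last at 80 s | everything together at the start | all else is in the flask from the start; the feed brings no volume worth counting | all else is in the flask from the start; the feed brings no volume worth counting |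
| time |  |  |  |  | 3.0 min | 3.0 min | 3.0 min | 3.0 min |

| run | time / s | target / % | cross product / % |
|---|---|---|---|
| oak | 20.0 | 3 | 8 |
| oak | 40.0 | 2 | 15 |
| oak | 50.0 | 4 | 18 |
| oak | 80.0 | 1 | 29 |
| oak | 90.0 | 2 | 25 |
| oak | 120 | 2 | 33 |
| alder | 20.0 | 3 | 1 |
| alder | 40.0 | 3 | 8 |
| alder | 50.0 | 4 | 11 |
| alder | 80.0 | 3 | 10 |
| alder | 90.0 | 3 | 13 |
| alder | 120 | 5 | 18 |
| cedar | 20.0 | 1 | 20 |
| cedar | 40.0 | 2 | 29 |
| cedar | 50.0 | 0 | 33 |
| cedar | 80.0 | 3 | 46 |
| cedar | 90.0 | 0 | 50 |
| cedar | 120 | 1 | 60 |
| larch | 10.0 | 4 | 5 |
| larch | 15.0 | 4 | 7 |
| larch | 30.0 | 5 | 13 |
| larch | 60.0 | 0 | 21 |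
| larch | 120 | 1 | 31 |

(scatter of a reading: 1.5 percentage points)



- the flask that comes out highest in share of target in target plus cross product, or "all alike" when all lie within 1.5 percentage points (Sunday's / Thursday's / Saturday's / Tuesday's / all alike)
- share of target in target plus cross product at the end, Sunday's
- share of target in target plus cross product at the end, Thursday's
- share of target in target plus cross product at the end, Saturday's
- share of target in target plus cross product at the end, Tuesday's

Target scatters round a flat level in the earlier runs. So I set its mean against the cross product at the last reading. Alder, at 32 mM of second substrate, gives 0.194. Cedar, at 130 mM, gives 0.0194. The logarithm of that fall over the logarithm of the rise in charge is 1.64. Call this the fork slope, the steepness of the fork ratio against second substrate.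

Two people read this differently. The first says the ratio belongs to the charges, and the four flasks share their charges. Dosing then moves nothing: oak's ratio, 0.0707, gives a share of 6.60% in each flask, so all alike.

The second made the forecast, holding that “the coupling partner is quickly scavenged by the second substrate”. It names Saturday's, at 25% (range 9% to 45%), against 4.6% for Sunday's, 4.8% for Thursday's and 4.6% for Tuesday's.

I side with the second on direction, not on size. Saturday's flask, counting the feed without consumption, holds on time-average 77.8% of its charge. Through the slope, oak's ratio becomes 0.107, a share of 9.65%, lower than the forecast. The earlier runs hold the coupling partner at 16.9 mM, so the slope is silent on Sunday's and Tuesday's.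

The flasks give 4.51% for Sunday's, 5.92% for Thursday's, 13.5% for Saturday's and 4.46% for Tuesday's. So Saturday's comes out highest. The first view holds among Sunday's, Thursday's and Tuesday's, which spread by 1.5 percentage points, less than the margin.

    second substrate + coupling partner → second product (k = 0.436 M⁻¹ s⁻¹)
    starting material + coupling partner → target (k = 1.61 M⁻¹ s⁻¹)
    starting material + second substrate → cross product (k = 0.172 M⁻¹ s⁻¹)
    target ⇌ isomer of the product (K = 11.0, k = 0.245 s⁻¹)
    starting material ⇌ dormant form (K = 0.913, k = 1.15 s⁻¹)

Saturday's fork ratio at 3.00 min is 0.156. Against Thursday's, the slope reads that as 37.3 mM of second substrate, not the 50.6 mM of my time-average. Half of the turnover into target up to that time was done by 0.382 min, when the feed had brought 28.6% of the charge. A neighbour of Saturday's is charged with 16 mM of second substrate. The slope lifts the ratio to 1.56, a share of 61.0%. That flask holds target 5.89% and cross product 6.24%, a share of 48.5%, lower than reckoned.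

The runs were generated by integration for an exercise.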